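The readings come from a simulation from invented constants; the scatter is artificial.

6.55 monomer units per chain is the reckoning for this flask, charged with 0.20 M of free monomer and 16 mM of initiator. The number is its units per initiator: the monomer in chains at the end of a run, divided by the initiator charged. It equals the average asked for, the number-average degree of polymerisation, if each initiator used begins one chain and the initiator is used up.

all flasks: initiator 16 mM
- alder: free monomer 0.20 M; transfer agent 1 mM; run made earlier
- elm: free monomer 0.20 M; transfer agent 1.5 mM; run made earlier
- ash: free monomer 0.40 M; transfer agent 2 mM; run made earlier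
- flask: free monomer 0.20 M; transfer agent 2.00 mM; time 30 min

| run | time / min | monomer in chains / % | free monomer / % |
|---|---|---|---|
| alder | 3.00 | 26.3 | 55.1 |
| alder | 5.00 | 37.3 | 37.0 |
| alder | 10.0 | 50.5 | 13.8 |
| alder | 20.0 | 53.2 | 4.6 |
| alder | 40.0 | 53.1 | 0.3 |
| elm | 3.00 | 25.6 | 54.8 |
| elm | 5.00 | 37.0 | 38.3 |
| elm | 10.0 | 49.8 | 14.6 |
| elm | 20.0 | 54.0 | 2.7 |
| elm | 40.0 | 51.2 | 0 |
| ash | 8.00 | 44.7 | 22.2 |
| ash | 15.0 | 50.7 | 7.1 |
| ash | 20.0 | 50.3 | 6.4 |
| ash | 30.0 | 51.0 | 0.9 |
| ash | 40.0 | 52.8 | 1.2 |

(standard deviation of a reading: 1 percentage point)

- average number of monomer units in a chain (chains begun, living or dead) at 30 min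
- part of the free monomer that has reacted at 30 min

- the average divides the monomer in chains by the number of chains begun, living and dead together
- on the list of suspects stand: living end + transfer agent -> dead chain; free monomer + initiator -> living end + monomer in chains; free monomer + living end -> monomer in chains + living end; free monomer -> uncatalysed product; living end + monomer in chains -> dead end
- the earlier runs do not show the number of chains; that part of a forecast is a guess

units per initiator = end share of monomer in chains × free monomer charged / initiator charged
= 52.4 % × 0.20 M / 16 mM = 6.55

Transfer agent, on the list of suspects, stops a living end and begins no chain, so by hand it should leave the count of chains alone, and this flask's 2.00 mM of it stands against 16 mM of initiator; the alder and elm runs, with 1 mM and 1.5 mM, end at 53.1 % and 51.2 %, each reading with a scatter of 1 percentage point. Doubling the free monomer should double the ratio if the share holds, and the ash run, at 0.40 M and with 2 mM of transfer agent, ends at 52.8 %. Initiator stood at 16 mM in each run, so its use remains a guess. As for time, the ash run, at its own charge, reads 0.9 % of free monomer at 30.0 min, and that single reading, with its scatter, taken over to this flask suggests a conversion near 99.1 %.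

The forecast gave 99 % and, higher than this reckoning, an average of 7.5, judging that “most of the 16 mM initiator probably starts chains”.

The flask gives 6.60 and 99.0 %, with 0.80 % of its initiator left at 30.0 min. Its own end share of 52.4 % gives 6.60 units per initiator used.

    living end + transfer agent → dead chain (kL = 0.360 L mol⁻¹ s⁻¹)
    free monomer + initiator → living end + monomer in chains (k = 0.0760 L mol⁻¹ s⁻¹)
    free monomer + living end → monomer in chains + living end, rate k3*[living end]*[free monomer] (k = 0.160 L mol⁻¹ s⁻¹)
    free monomer → uncatalysed product (k = 0.00130 s⁻¹)
    living end + monomer in chains → dead end (k = 0.00900 L mol⁻¹ s⁻¹)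

For the neighbour charged with 0.080 M of free monomer, the same share gives 2.62 units per initiator charged, or 3.04 per initiator used, with 14 % of that neighbour's initiator left at the asked time. The computed average there is 2.95.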